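**Assumption:** ketoisophorone, (2E)-3-methylpent-2-en-4-yn-1-ol and the C10 dialdehyde are taken as catalogue chemicals. Chain locants C1–C18 are those of the octadecane chain of the target (C2 = carbonyl carbon, C18 = alkyne carbon on the ring). All polyene work is done under argon in dim light.

## Retrosynthetic overview

1. Target ⇒ C25 allylic phosphonate + C6 keto-enal: Horner–Wadsworth–Emmons (HWE) at C5=C6, aldehyde chosen over the methyl ketone.
2. C25 phosphonate ⇒ C15 enynal + C10 bis-phosphonate: mono-HWE at C13=C14, with C14 as the electrophile so the isomerisation-prone 15E enyne never sits in an allyl anion.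
3. C15 enynal ⇒ hindered ring-ketone tosylhydrazone + (E)-enyne by the new palladium-carbene alkynylation, which makes the ring–C18 bond and the tetrasubstituted ring alkene in one step.
4. The stereocentre comes from ketoisophorone by ene-reductase reduction (sets the methyl centre), then substrate-controlled carbonyl reduction (relays it to the carbinol).
5. No ring is formed: ring A is carried intact from ketoisophorone. Both C6 termini come from the same (E)-enynol.

## Route

Step 1
Reactants: 1 ketoisophorone (2,6,6-trimethylcyclohex-2-ene-1,4-dione)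
Product: 2 (6R)-levodione ((6R)-2,2,6-trimethylcyclohexane-1,4-dione)
Conditions: ene-reductase OYE2, NADP+ (cat.), glucose dehydrogenase, D-glucose (1.5 equiv), K2HPO4/KH2PO4 buffer pH 6.5, 30 °C, short run
Reagents that add atoms: none
Why: Flavin-dependent ene-reductase reduction (asymmetric conjugate reduction) adds hydride and a proton anti across the enedione C=C in the enzyme pocket and sets the methyl-bearing centre as R, while pH 6.5 and a short run limit racemisation of this α-stereocentre.

Step 2
Reactants: 2 (6R)-levodione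
Product: 3 (4R,6R)-actinol ((4R,6R)-4-hydroxy-2,2,6-trimethylcyclohexan-1-one; OH trans to the 6-methyl)
Conditions: H2 (5 bar), Raney Ni, MeOH, 25 °C; recrystallise (iPr2O/hexane)
Reagents that add atoms: none
Why: Substrate-controlled heterogeneous carbonyl hydrogenation: the C1 carbonyl between CMe2 and CHMe is too hindered to react, and hydrogen reaches the C4 carbonyl from the face away from the axial C2 methyl, giving the axial alcohol trans to the C6 methyl (4R), the minor cis isomer being removed by crystallisation.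

Step 3
Reactants: 3 (4R,6R)-actinol
Product: 4 (4R,6R)-4-[(tert-butyldimethylsilyl)oxy]-2,2,6-trimethylcyclohexan-1-one
Conditions: TBSCl (1.2 equiv), imidazole (2.5 equiv), DMF, 25 °C
Reagents that add atoms: tert-butyldimethylsilyl chloride, CC(C)(C)[Si](C)(C)Cl
Why: Imidazole-promoted silyl ether formation masks the only hydroxyl against the base and palladium of step 6 without touching the hindered ketone.

Step 4
Reactants: 4 (4R,6R)-4-[(tert-butyldimethylsilyl)oxy]-2,2,6-trimethylcyclohexan-1-one
Product: 5 N'-[(1E,4R,6R)-4-[(tert-butyldimethylsilyl)oxy]-2,2,6-trimethylcyclohexylidene]-4-methylbenzenesulfonohydrazide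
Conditions: TsNHNH2 (1.2 equiv), AcOH (cat.), EtOH, 70 °C; crystallise
Reagents that add atoms: 4-methylbenzenesulfonohydrazide, Cc1ccc(cc1)S(=O)(=O)NN
Why: Acid-catalysed hydrazone condensation gives the N-tosylhydrazone with the N–N bond turned away from the quaternary carbon; any epimerisation at C6 is harmless because that centre becomes sp2 in step 6.

Step 5
Reactants: 6 (2E)-3-methylpent-2-en-4-yn-1-ol
Product: 7 tert-butyldimethyl{[(2E)-3-methylpent-2-en-4-yn-1-yl]oxy}silane
Conditions: TBSCl (1.1 equiv), imidazole (2 equiv), CH2Cl2, 0 → 25 °C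
Reagents that add atoms: tert-butyldimethylsilyl chloride, CC(C)(C)[Si](C)(C)Cl
Why: Standard silylation of the primary allylic alcohol prevents alkoxide oxidation in step 6 and leaves the E enyne untouched.

Step 6
Reactants: 5 N'-[(1E,4R,6R)-4-[(tert-butyldimethylsilyl)oxy]-2,2,6-trimethylcyclohexylidene]-4-methylbenzenesulfonohydrazide; 7 tert-butyldimethyl{[(2E)-3-methylpent-2-en-4-yn-1-yl]oxy}silane
Product: 9 bis-TBS C15 enyne (tert-butyl{[(1R)-4-[(3E)-5-{[tert-butyl(dimethyl)silyl]oxy}-3-methylpent-3-en-1-yn-1-yl]-3,5,5-trimethylcyclohex-3-en-1-yl]oxy}dimethylsilane), via diazoalkane 8 (not isolated)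
Conditions: Pd(OAc)2 (5 mol %), P(2-furyl)3 (20 mol %), 1,4-benzoquinone (2 equiv), LiOtBu (3.5 equiv), 1,4-dioxane, 80 °C, slow addition of 7 (2 equiv)
Reagents that add atoms: none
Why: Proposed new method: LiOtBu turns hydrazone 5 into diazoalkane 8 (Bamford–Stevens), which is trapped by the alkynyl–divalent palladium species formed from 7 to give a palladium carbene; 1,1-migratory insertion of the slim, linear alkynyl group into this carbene flanked by CMe2 and CHMe makes the ring–C18 bond, and since the quaternary neighbour has no hydrogen, syn β-hydride elimination can only use the single C–H on the methyl-bearing carbon, so the tetrasubstituted ring alkene forms regiospecifically and without any carbocation that could scramble the 15E enyne, after which benzoquinone returns zerovalent palladium to divalent palladium; the closest known reaction types are the palladium-catalysed oxidative coupling of N-tosylhydrazones with terminal alkynes to 1,3-enynes and the Barluenga coupling, neither shown on an α-quaternary, α'-branched cyclohexanone hydrazone to give a fully substituted enyne.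

Step 7
Reactants: 9 bis-TBS C15 enyne
Product: 10 (1R)-4-[(3E)-5-hydroxy-3-methylpent-3-en-1-yn-1-yl]-3,5,5-trimethylcyclohex-3-en-1-ol
Conditions: Bu4NF (3 equiv), THF, 0 → 25 °C
Reagents that add atoms: none
Why: Fluoride-mediated desilylation removes both TBS groups under non-acidic conditions, so no propargyl or allyl cation can isomerise the E enyne.

Step 8
Reactants: 10 (1R)-4-[(3E)-5-hydroxy-3-methylpent-3-en-1-yn-1-yl]-3,5,5-trimethylcyclohex-3-en-1-ol
Product: 11 (2E)-5-[(4R)-4-hydroxy-2,6,6-trimethylcyclohex-1-en-1-yl]-3-methylpent-2-en-4-ynal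
Conditions: MnO2 (activated, 15 equiv), CH2Cl2, 25 °C, dark
Reagents that add atoms: none
Why: Chemoselective allylic oxidation with MnO2 converts only the primary allylic alcohol into the enal, while the non-allylic ring carbinol (the stereocentre) is not oxidised.

Step 9
Reactants: 12 (2E,4E,6E)-2,7-dimethylocta-2,4,6-trienedial
Product: 13 (2E,4E,6E)-2,7-dimethylocta-2,4,6-triene-1,8-diol
Conditions: NaBH4 (0.6 equiv), MeOH/THF, 0 °C
Reagents that add atoms: none
Why: Borohydride 1,2-reduction of both enal carbonyls at low temperature gives the bis-allylic diol with the triene geometry unchanged.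

Step 10
Reactants: 13 (2E,4E,6E)-2,7-dimethylocta-2,4,6-triene-1,8-diol
Product: 14 (2E,4E,6E)-1,8-dibromo-2,7-dimethylocta-2,4,6-triene
Conditions: PBr3 (0.7 equiv), pyridine (cat.), Et2O, −20 → 0 °C, dark; used crude at once
Reagents that add atoms: phosphorus tribromide, BrP(Br)Br
Why: PBr3 bromination (bromophosphite ester then SN2 displacement by bromide) converts both primary allylic alcohols to bromides and keeps the all-E triene.

Step 11
Reactants: 14 (2E,4E,6E)-1,8-dibromo-2,7-dimethylocta-2,4,6-triene
Product: 15 tetraethyl [(2E,4E,6E)-2,7-dimethylocta-2,4,6-triene-1,8-diyl]bis(phosphonate)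
Conditions: P(OEt)3 (excess), 100 °C, then remove volatiles
Reagents that add atoms: triethyl phosphite, CCOP(OCC)OCC
Why: Michaelis–Arbuzov reaction: SN2 attack of the phosphite on each primary allylic bromide and dealkylation by bromide give the bis-phosphonate.

Step 12
Reactants: 11 (2E)-5-[(4R)-4-hydroxy-2,6,6-trimethylcyclohex-1-en-1-yl]-3-methylpent-2-en-4-ynal; 15 tetraethyl [(2E,4E,6E)-2,7-dimethylocta-2,4,6-triene-1,8-diyl]bis(phosphonate)
Product: 16 diethyl {(2E,4E,6E,8E,10E)-13-[(4R)-4-hydroxy-2,6,6-trimethylcyclohex-1-en-1-yl]-2,7,11-trimethyltrideca-2,4,6,8,10-pentaen-12-yn-1-yl}phosphonate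
Conditions: 15 (4 equiv), KN(SiMe3)2 (3 equiv), THF, −78 °C; then 11 (1 equiv) added slowly, −78 → 0 °C; excess 15 recovered
Reagents that add atoms: none
Why: Horner–Wadsworth–Emmons olefination: the mono-anion of the excess bis-phosphonate adds to the enal and loses diethyl phosphate to give the E C13=C14 alkene, and because the 15E enyne belongs to the electrophile it is never part of an allyl anion and keeps its geometry.

Step 13
Reactants: 6 (2E)-3-methylpent-2-en-4-yn-1-ol
Product: 17 (3E)-5-hydroxy-3-methylpent-3-en-2-one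
Conditions: (Ph3P)AuNTf2 (2 mol %), 1,4-dioxane/H2O (4:1), 60 °C
Reagents that add atoms: water, O
Why: Gold-catalysed Markovnikov alkyne hydration: π-activation, attack of water at the internal alkyne carbon and tautomerisation give the methyl ketone, and the E geometry keeps the hydroxymethyl group away from the alkyne so no furan can form.

Step 14
Reactants: 17 (3E)-5-hydroxy-3-methylpent-3-en-2-one
Product: 18 (2E)-3-methyl-4-oxopent-2-enal
Conditions: MnO2 (activated, 15 equiv), CH2Cl2, 25 °C; used as a titrated solution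
Reagents that add atoms: none
Why: MnO2 allylic oxidation of the primary allylic alcohol gives the γ-oxo-enal without touching the ketone or the E alkene.

Step 15
Reactants: 16 diethyl {(2E,4E,6E,8E,10E)-13-[(4R)-4-hydroxy-2,6,6-trimethylcyclohex-1-en-1-yl]-2,7,11-trimethyltrideca-2,4,6,8,10-pentaen-12-yn-1-yl}phosphonate; 18 (2E)-3-methyl-4-oxopent-2-enal
Product: 19 (3E,5E,7E,9E,11E,13E,15E)-18-[(4R)-4-hydroxy-2,6,6-trimethylcyclohex-1-en-1-yl]-3,7,12,16-tetramethyloctadeca-3,5,7,9,11,13,15-heptaen-17-yn-2-one
Conditions: 16, KN(SiMe3)2 (2.05 equiv), THF, −78 °C; then 18 (1.2 equiv), −78 → −20 °C; NH4Cl quench; chromatography and crystallisation in dim light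
Reagents that add atoms: none
Why: Horner–Wadsworth–Emmons olefination at the aldehyde of the γ-oxo-enal, which is far more electrophilic than the conjugated methyl ketone, gives the E C5=C6 alkene in the same way that ylides join γ-oxo-enal C5 units in industrial retinoid synthesis.

## Compound list

1 | ketoisophorone (2,6,6-trimethylcyclohex-2-ene-1,4-dione) | CC1=CC(=O)CC(C)(C)C1=O | starting material
2 | (6R)-levodione, (6R)-2,2,6-trimethylcyclohexane-1,4-dione | O=C1[C@H](C)CC(=O)CC1(C)C | intermediate
3 | (4R,6R)-actinol, (4R,6R)-4-hydroxy-2,2,6-trimethylcyclohexan-1-one | O=C1[C@H](C)C[C@@H](O)CC1(C)C | intermediate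
4 | (4R,6R)-4-[(tert-butyldimethylsilyl)oxy]-2,2,6-trimethylcyclohexan-1-one | O=C1[C@H](C)C[C@@H](O[Si](C)(C)C(C)(C)C)CC1(C)C | intermediate
5 | N'-[(1E,4R,6R)-4-[(tert-butyldimethylsilyl)oxy]-2,2,6-trimethylcyclohexylidene]-4-methylbenzenesulfonohydrazide | Cc1ccc(cc1)S(=O)(=O)N/N=C1\[C@H](C)C[C@@H](O[Si](C)(C)C(C)(C)C)CC1(C)C | intermediate
6 | (2E)-3-methylpent-2-en-4-yn-1-ol | C#C/C(C)=C/CO | starting material
7 | tert-butyldimethyl{[(2E)-3-methylpent-2-en-4-yn-1-yl]oxy}silane | C#C/C(C)=C/CO[Si](C)(C)C(C)(C)C | intermediate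
8 | diazoalkane, (4R,6R)-4-[(tert-butyldimethylsilyl)oxy]-1-diazo-2,2,6-trimethylcyclohexane | [N-]=[N+]=C1[C@H](C)C[C@@H](O[Si](C)(C)C(C)(C)C)CC1(C)C | intermediate (not isolated)
9 | bis-TBS C15 enyne, tert-butyl{[(1R)-4-[(3E)-5-{[tert-butyl(dimethyl)silyl]oxy}-3-methylpent-3-en-1-yn-1-yl]-3,5,5-trimethylcyclohex-3-en-1-yl]oxy}dimethylsilane | CC(C)(C)[Si](C)(C)OC/C=C(\C)C#CC1=C(C)C[C@@H](O[Si](C)(C)C(C)(C)C)CC1(C)C | intermediate
10 | (1R)-4-[(3E)-5-hydroxy-3-methylpent-3-en-1-yn-1-yl]-3,5,5-trimethylcyclohex-3-en-1-ol | OC/C=C(\C)C#CC1=C(C)C[C@@H](O)CC1(C)C | intermediate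
11 | (2E)-5-[(4R)-4-hydroxy-2,6,6-trimethylcyclohex-1-en-1-yl]-3-methylpent-2-en-4-ynal | O=C/C=C(\C)C#CC1=C(C)C[C@@H](O)CC1(C)C | intermediate
12 | (2E,4E,6E)-2,7-dimethylocta-2,4,6-trienedial | O=C/C(C)=C/C=C/C=C(C)/C=O | starting material
13 | (2E,4E,6E)-2,7-dimethylocta-2,4,6-triene-1,8-diol | OC/C(C)=C/C=C/C=C(C)/CO | intermediate
14 | (2E,4E,6E)-1,8-dibromo-2,7-dimethylocta-2,4,6-triene | BrC/C(C)=C/C=C/C=C(C)/CBr | intermediate
15 | tetraethyl [(2E,4E,6E)-2,7-dimethylocta-2,4,6-triene-1,8-diyl]bis(phosphonate) | CCOP(=O)(OCC)C/C(C)=C/C=C/C=C(C)/CP(=O)(OCC)OCC | intermediate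
16 | diethyl {(2E,4E,6E,8E,10E)-13-[(4R)-4-hydroxy-2,6,6-trimethylcyclohex-1-en-1-yl]-2,7,11-trimethyltrideca-2,4,6,8,10-pentaen-12-yn-1-yl}phosphonate | CCOP(=O)(OCC)C/C(C)=C/C=C/C=C(C)/C=C/C=C(\C)C#CC1=C(C)C[C@@H](O)CC1(C)C | intermediate
17 | (3E)-5-hydroxy-3-methylpent-3-en-2-one | CC(=O)/C(C)=C/CO | intermediate
18 | (2E)-3-methyl-4-oxopent-2-enal | CC(=O)/C(C)=C/C=O | intermediate
19 | (3E,5E,7E,9E,11E,13E,15E)-18-[(4R)-4-hydroxy-2,6,6-trimethylcyclohex-1-en-1-yl]-3,7,12,16-tetramethyloctadeca-3,5,7,9,11,13,15-heptaen-17-yn-2-one | CC(=O)/C(C)=C/C=C/C(C)=C/C=C/C=C(C)/C=C/C=C(\C)C#CC1=C(C)C[C@@H](O)CC1(C)C | target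

## Step count and risk

Total step count: 15. Longest linear sequence: 9 steps (1, 2, 3, 4, 6, 7, 8, 12, 15).

**Step 6 (the proposed new method).** The hindered diazoalkane may instead undergo a 1,2-hydrogen shift to the ring alkene, the alkyne may homocouple, or palladium may end up on the face that has no syn β-hydrogen. The fallback uses known chemistry and sets out from ketone 4 and alkyne 7, skipping step 4. Alkyne 7 is deprotonated with n-BuLi (THF, −78 °C) and added to ketone 4 to give the tertiary propargylic alcohol F1 (carbinol configuration not controlled and of no consequence). F1 is then dehydrated under E2-type conditions (POCl3, pyridine, 60 °C, or Burgess reagent), where only the hydrogen on the methyl-bearing carbon can be lost. This comes back to the route at 9.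

**Step 12 (mono-olefination of a symmetrical bis-phosphonate).** The risks are double olefination and partial Z formation next to the phosphonate. The fallback inverts the polarity at C13=C14 and sets out from diol 10, dial 12 and alcohol 17. Diol 10 is treated with Ph3P·HBr (MeOH, 25 °C) to give the allylic phosphonium bromide F2. A Wittig reaction of F2 with excess 12 (NaOMe, CH2Cl2, −10 °C) gives the C25 aldehyde F3. Separately, 17 is turned into the allylic bromide F4 (CBr4, PPh3, CH2Cl2, 0 °C) and then, by Arbuzov reaction with P(OEt)3, into the keto-phosphonate F5. HWE of F5 with F3 (NaH, THF, 0 °C) comes back to the route at 19. The price is that the 15E enyne then passes through an allylic ylide, so 15Z material has to be removed by HPLC.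

**Step 15 (union with the small, sensitive γ-oxo-enal 18).** The risks are conjugate addition, enolisation of the methyl ketone and loss of volatile 18. The fallback sets out from 16 and builds the enone terminus last. HWE of 16 with commercial 2,2-dimethoxyacetaldehyde (KN(SiMe3)2, THF, −78 → 0 °C) gives the C27 dimethyl acetal F6. Brief hydrolysis (aqueous oxalic acid, acetone, 0 °C, dark) gives the C27 aldehyde F7. A Wittig reaction of F7 with the purchased stabilised ylide 3-(triphenylphosphoranylidene)butan-2-one (toluene, 60 °C) forms the E C3=C4 alkene and comes back to the route at 19. This fallback also bypasses steps 13 and 14.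

## Further compounds

F1 | step 6 | tertiary propargylic alcohol, (4R,6R)-4-[(tert-butyldimethylsilyl)oxy]-1-[(3E)-5-[(tert-butyldimethylsilyl)oxy]-3-methylpent-3-en-1-yn-1-yl]-2,2,6-trimethylcyclohexan-1-ol | CC(C)(C)[Si](C)(C)OC/C=C(\C)C#CC1(O)[C@H](C)C[C@@H](O[Si](C)(C)C(C)(C)C)CC1(C)C
F2 | step 12 | allylic phosphonium bromide, [(2E)-5-[(4R)-4-hydroxy-2,6,6-trimethylcyclohex-1-en-1-yl]-3-methylpent-2-en-4-yn-1-yl]triphenylphosphonium bromide | [Br-].c1ccccc1[P+](c1ccccc1)(c1ccccc1)C/C=C(\C)C#CC1=C(C)C[C@@H](O)CC1(C)C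
F3 | step 12 | C25 aldehyde, (2E,4E,6E,8E,10E)-13-[(4R)-4-hydroxy-2,6,6-trimethylcyclohex-1-en-1-yl]-2,7,11-trimethyltrideca-2,4,6,8,10-pentaen-12-ynal | O=C/C(C)=C/C=C/C=C(C)/C=C/C=C(\C)C#CC1=C(C)C[C@@H](O)CC1(C)C
F4 | step 12 | allylic bromide, (3E)-5-bromo-3-methylpent-3-en-2-one | CC(=O)/C(C)=C/CBr
F5 | step 12 | keto-phosphonate, diethyl [(2E)-3-methyl-4-oxopent-2-en-1-yl]phosphonate | CC(=O)/C(C)=C/CP(=O)(OCC)OCC
F6 | step 15 | C27 dimethyl acetal, (1R)-4-[(3E,5E,7E,9E,11E,13E)-15,15-dimethoxy-3,7,12-trimethylpentadeca-3,5,7,9,11,13-hexaen-1-yn-1-yl]-3,5,5-trimethylcyclohex-3-en-1-ol | COC(OC)/C=C/C(C)=C/C=C/C=C(C)/C=C/C=C(\C)C#CC1=C(C)C[C@@H](O)CC1(C)C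
F7 | step 15 | C27 aldehyde, (2E,4E,6E,8E,10E,12E)-15-[(4R)-4-hydroxy-2,6,6-trimethylcyclohex-1-en-1-yl]-4,9,13-trimethylpentadeca-2,4,6,8,10,12-hexaen-14-ynal | O=C/C=C/C(C)=C/C=C/C=C(C)/C=C/C=C(\C)C#CC1=C(C)C[C@@H](O)CC1(C)C
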